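**Plan**
- Ring A has oxygen on C2 and C4, the carboxyl on C1 and the 2-oxoalkyl chain on C6. This is the pattern of a cyclohexane-1,3-dione (C2 and C4 as carbonyls) with an ester on C1, so the arene is built as its dihydro form by a Claisen-type closure and oxidized afterwards.
- Retrosynthetic cuts, in order: ring bond C3–C4 (Dieckmann closure of an acetyl CH3 onto a methyl ester), ring bond C1–C6 (Michael addition of benzyl acetoacetate to an enoate), C5=C6 (Wittig), and side-chain bond C1'–C2' (Meldrum's acid homologation of O-benzylated 12-hydroxydodecanoic acid).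
- Forward: the chain is made first (acid, β-keto ester, ketal, aldehyde, enoate), the acetoacetate is added, ring A closes as the only ring, and it is aromatized with methylation of the C4 oxygen. Ketal hydrolysis and one hydrogenolysis of both benzyl groups finish the synthesis.
- Stereochemistry: the target is achiral. The two centres formed in the Michael step (future C1 and C6) are left uncontrolled and disappear on aromatization.

Key step: step 7

Remark: a 2-(2-oxoalkyl)benzoic acid can equilibrate with its cyclic lactol; the open keto acid of the target SMILES is taken as the compound to be made, and the last step is kept neutral so that no dehydration to an isocoumarin should occur.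

**Route**

Step 1
Reactants: 1 12-hydroxydodecanoic acid
Product: 2 12-(benzyloxy)dodecanoic acid
Conditions: NaH (2.5 equiv), BnBr (1.1 equiv), THF–DMF, 0 °C → rt; aq. HCl work-up
Reagents that add atoms: benzyl bromide, BrCc1ccccc1
Why: Williamson ether synthesis on the disodium carboxylate–alkoxide, in which the alkoxide is by far the stronger nucleophile, so one equivalent of benzyl bromide should end up on the C12 oxygen and the acid is recovered on acidification.

Step 2
Reactants: 2 12-(benzyloxy)dodecanoic acid; 3 2,2-dimethyl-1,3-dioxane-4,6-dione (Meldrum's acid)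
Product: 5 methyl 14-(benzyloxy)-3-oxotetradecanoate, via acyl Meldrum's acid 4 (not isolated)
Conditions: DCC, DMAP, CH2Cl2, 0 °C → rt; filter; MeOH, reflux
Reagents that add atoms: methanol, CO
Why: Carbodiimide-mediated C-acylation of Meldrum's acid followed by methanolysis, which opens the acyl dioxanedione with loss of acetone and CO2, is the standard two-carbon homologation of a carboxylic acid to a β-keto ester.

Step 3
Reactants: 5 methyl 14-(benzyloxy)-3-oxotetradecanoate
Product: 6 methyl 2-{2-[11-(benzyloxy)undecyl]-1,3-dioxolan-2-yl}acetate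
Conditions: HOCH2CH2OH (3 equiv), p-TsOH·H2O (cat.), toluene, reflux, Dean–Stark
Reagents that add atoms: ethylene glycol, OCCO
Why: Acid-catalysed ketalization driven by azeotropic removal of water masks the ketone (future C2' carbonyl) as a base-stable dioxolane, as is routine for β-keto esters, and leaves the benzyl ether untouched.

Step 4
Reactants: 6 methyl 2-{2-[11-(benzyloxy)undecyl]-1,3-dioxolan-2-yl}acetate
Product: 7 2-{2-[11-(benzyloxy)undecyl]-1,3-dioxolan-2-yl}acetaldehyde
Conditions: i-Bu2AlH (1.1 equiv), CH2Cl2, −78 °C; MeOH, then aq. potassium sodium tartrate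
Reagents that add atoms: none
Why: Partial ester reduction with i-Bu2AlH at −78 °C, in which the tetrahedral aluminium hemiacetal, held by chelation to a dioxolane oxygen, should persist until the quench and then collapse to the aldehyde, which is used crude because β-alkoxy aldehydes can eliminate on silica.

Step 5
Reactants: 7 2-{2-[11-(benzyloxy)undecyl]-1,3-dioxolan-2-yl}acetaldehyde; 8 methyl (triphenylphosphoranylidene)acetate
Product: 9 methyl (E)-4-{2-[11-(benzyloxy)undecyl]-1,3-dioxolan-2-yl}but-2-enoate
Conditions: CH2Cl2, rt
Reagents that add atoms: none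
Why: Wittig olefination with a stabilized ylide is neutral, should give mainly the E-enoate, and the alkene geometry is of no consequence because this double bond is consumed in the next step.

Step 6
Reactants: 9 methyl (E)-4-{2-[11-(benzyloxy)undecyl]-1,3-dioxolan-2-yl}but-2-enoate; 10 benzyl 3-oxobutanoate (benzyl acetoacetate)
Product: 11 1-benzyl 5-methyl 2-acetyl-3-{[2-(11-(benzyloxy)undecyl)-1,3-dioxolan-2-yl]methyl}pentanedioate (racemic, mixture of diastereomers)
Conditions: 10 (1.5 equiv), DBU (0.2 equiv), MeCN, rt → 40 °C
Reagents that add atoms: none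
Why: Michael addition of the β-keto ester enolate to the enoate β-carbon (future C1–C6 bond) under catalytic amidine base, with the excess acetoacetate buffering the medium so that the γ-CH2 next to the ketal is not deprotonated; the two new stereocentres form without control and are removed in step 8.

Step 7
Reactants: 11 1-benzyl 5-methyl 2-acetyl-3-{[2-(11-(benzyloxy)undecyl)-1,3-dioxolan-2-yl]methyl}pentanedioate
Product: 12 benzyl 2-{[2-(11-(benzyloxy)undecyl)-1,3-dioxolan-2-yl]methyl}-4,6-dioxocyclohexane-1-carboxylate (racemic, largely enolized)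
Conditions: KOt-Bu (2.2 equiv), THF–t-BuOH, 0 °C → 50 °C; AcOH, 0 °C, then cold aq. citric acid to pH 4
Reagents that add atoms: none
Why: KOt-Bu first gives the stabilized β-keto ester enolate; by proton exchange through t-BuOH a small share of the isomeric enolate at the acetyl methyl group (future C3) is present, and this carbon adds to the methyl ester carbonyl (future C4) and expels methoxide in an intramolecular Claisen (Dieckmann) condensation. The closest known reaction type is the base-mediated cyclization of acetoacetate–crotonate Michael adducts to 6-alkyl-2,4-dioxocyclohexanecarboxylates (dihydroresorcylates). Ring A closes in a 6-exo-trig mode. No stereocentre is created, and the two existing centres (C1, C6) may epimerize freely because both vanish on aromatization. The step needs regioselective closure, and the substrate secures it by ring size: every other enolate–ester pairing would give a four-membered ring, the benzyl ester lies inside the delocalized enolate and is shielded from alkoxide exchange, and O-acylation to the enol lactone is reversible. Deprotonation of the acidic cyclic β-diketone product (hence two equivalents of base) should pull all equilibria, retro-Michael included, toward the carbocycle.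

Step 8
Reactants: 12 benzyl 2-{[2-(11-(benzyloxy)undecyl)-1,3-dioxolan-2-yl]methyl}-4,6-dioxocyclohexane-1-carboxylate
Product: 14 benzyl 2-[13-(benzyloxy)-2-oxotridecyl]-6-hydroxy-4-methoxybenzoate, via dioxolane aryl methyl ether 13 (not isolated)
Conditions: I2 (2 equiv), MeOH, reflux; aq. Na2S2O3, extract; crude in THF–1 M HCl, rt
Reagents that add atoms: methanol, CO; water, O
Why: Iodine–methanol oxidative aromatization of a cyclohexane-1,3-dione, in which acid-catalysed enol etherification should take place at the unhindered C4 carbonyl (the C2 enol is hydrogen-bonded to the ester) and α-iodination with loss of HI delivers the anisole, after which aqueous acid completes the hydrolysis of the dioxolane, which the liberated HI will already have partly exchanged, to the ketone.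

Step 9
Reactants: 14 benzyl 2-[13-(benzyloxy)-2-oxotridecyl]-6-hydroxy-4-methoxybenzoate
Product: 15 2-hydroxy-6-(13-hydroxy-2-oxotridecyl)-4-methoxybenzoic acid (CNP0165592.0)
Conditions: H2 (1 atm), Pd/C (10%), EtOAc–EtOH, rt
Reagents that add atoms: none
Why: Catalytic hydrogenolysis cleaves the benzyl ester and the benzyl ether in one neutral operation, while the non-conjugated ketone, the aryl methyl ether and the arene are not reduced over Pd/C at ambient pressure.

**Compound list**

1 | 12-hydroxydodecanoic acid | OCCCCCCCCCCCC(=O)O | starting material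
2 | 12-(benzyloxy)dodecanoic acid | O=C(O)CCCCCCCCCCCOCc1ccccc1 | intermediate
3 | 2,2-dimethyl-1,3-dioxane-4,6-dione (Meldrum's acid) | CC1(C)OC(=O)CC(=O)O1 | starting material
4 | 5-[12-(benzyloxy)-1-hydroxydodecylidene]-2,2-dimethyl-1,3-dioxane-4,6-dione | CC1(C)OC(=O)C(=C(O)CCCCCCCCCCCOCc2ccccc2)C(=O)O1 | intermediate
5 | methyl 14-(benzyloxy)-3-oxotetradecanoate | COC(=O)CC(=O)CCCCCCCCCCCOCc1ccccc1 | intermediate
6 | methyl 2-{2-[11-(benzyloxy)undecyl]-1,3-dioxolan-2-yl}acetate | COC(=O)CC1(CCCCCCCCCCCOCc2ccccc2)OCCO1 | intermediate
7 | 2-{2-[11-(benzyloxy)undecyl]-1,3-dioxolan-2-yl}acetaldehyde | O=CCC1(CCCCCCCCCCCOCc2ccccc2)OCCO1 | intermediate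
8 | methyl (triphenylphosphoranylidene)acetate | COC(=O)C=P(c1ccccc1)(c1ccccc1)c1ccccc1 | starting material
9 | methyl (E)-4-{2-[11-(benzyloxy)undecyl]-1,3-dioxolan-2-yl}but-2-enoate | COC(=O)/C=C/CC1(CCCCCCCCCCCOCc2ccccc2)OCCO1 | intermediate
10 | benzyl 3-oxobutanoate (benzyl acetoacetate) | CC(=O)CC(=O)OCc1ccccc1 | starting material
11 | 1-benzyl 5-methyl 2-acetyl-3-{[2-(11-(benzyloxy)undecyl)-1,3-dioxolan-2-yl]methyl}pentanedioate (racemic, mixture of diastereomers) | COC(=O)CC(CC1(CCCCCCCCCCCOCc2ccccc2)OCCO1)C(C(C)=O)C(=O)OCc1ccccc1 | intermediate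
12 | benzyl 2-{[2-(11-(benzyloxy)undecyl)-1,3-dioxolan-2-yl]methyl}-4,6-dioxocyclohexane-1-carboxylate (racemic, drawn as the triketo tautomer) | O=C(OCc1ccccc1)C1C(CC2(CCCCCCCCCCCOCc3ccccc3)OCCO2)CC(=O)CC1=O | intermediate
13 | benzyl 2-{[2-(11-(benzyloxy)undecyl)-1,3-dioxolan-2-yl]methyl}-6-hydroxy-4-methoxybenzoate | COc1cc(O)c(C(=O)OCc2ccccc2)c(CC2(CCCCCCCCCCCOCc3ccccc3)OCCO2)c1 | intermediate
14 | benzyl 2-[13-(benzyloxy)-2-oxotridecyl]-6-hydroxy-4-methoxybenzoate | COc1cc(O)c(C(=O)OCc2ccccc2)c(CC(=O)CCCCCCCCCCCOCc2ccccc2)c1 | intermediate
15 | 2-hydroxy-6-(13-hydroxy-2-oxotridecyl)-4-methoxybenzoic acid | COc1cc(O)c(C(=O)O)c(CC(=O)CCCCCCCCCCCO)c1 | target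

**Count and risks**

Total step count: 9. Longest linear sequence: 9 steps (from 1 to 15).

Steps most likely to fail:

Step 8. The HI released during the oxidation may open the dioxolane before ring A is aromatic, so that the freed ketone engages the neighbouring ester. The benzyl ester may also exchange with methanol, or methylation may not stay confined to the C4 oxygen. Fallback, from 12: dehydrogenation without acid and without methanol (DDQ, dioxane, rt → 60 °C) should give the resorcylate benzyl 2-{[2-(11-(benzyloxy)undecyl)-1,3-dioxolan-2-yl]methyl}-4,6-dihydroxybenzoate F1. Its C4 hydroxyl, the more acidic one and the one not hydrogen-bonded to the ester, is then methylated selectively (MeI, 1.1 equiv, K2CO3, acetone, rt). This rejoins the route at 13, which is carried through the aqueous-acid stage of step 8 to 14.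

Step 6. Conjugate addition to a β-alkyl enoate may be slow, and the base may instead deconjugate the enoate or open the dioxolane by β-elimination. Fallback, from 7 and 10: the other ring bond at C6 is formed (C5–C6 in place of C1–C6). Knoevenagel condensation (piperidine and AcOH, catalytic, CH2Cl2, 4 Å molecular sieves, 0 °C) should give the far more electrophilic alkylidene acetoacetate benzyl 2-acetyl-4-{2-[11-(benzyloxy)undecyl]-1,3-dioxolan-2-yl}but-2-enoate F2. A Lewis-base-catalysed Mukaiyama–Michael addition of 1-methoxy-1-(trimethylsilyloxy)ethene (LiOAc, catalytic, DMF, −45 → 0 °C) then gives the silyl enol ether 1-benzyl 5-methyl 3-{[2-(11-(benzyloxy)undecyl)-1,3-dioxolan-2-yl]methyl}-2-[1-(trimethylsilyloxy)ethylidene]pentanedioate F3. Hydrolysis on work-up with cold dilute citric acid rejoins the route at 11.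

Step 7. The acetyl methyl enolate is only a minor tautomer of the mono-anion, so closure may be slow and retro-Michael fragmentation or ester exchange by liberated methoxide may compete. Fallback, from 7: the same ring is closed from the complementary enone–malonate pairing. Wittig olefination with 1-(triphenylphosphoranylidene)propan-2-one (toluene, 80 °C) should give the enone (E)-5-{2-[11-(benzyloxy)undecyl]-1,3-dioxolan-2-yl}pent-3-en-2-one F4. Michael addition of dibenzyl malonate (KOt-Bu, catalytic, THF–t-BuOH, rt) gives dibenzyl 2-(1-{2-[11-(benzyloxy)undecyl]-1,3-dioxolan-2-yl}-4-oxopentan-2-yl)propanedioate F5. Its methyl ketone enolate then closes onto a benzyl ester with loss of benzyl alcohol (KOt-Bu, 2 equiv, THF, rt → 50 °C; AcOH quench), which rejoins the route at 12.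

**Further compounds**

F1 | step 8 | benzyl 2-{[2-(11-(benzyloxy)undecyl)-1,3-dioxolan-2-yl]methyl}-4,6-dihydroxybenzoate | Oc1cc(O)c(C(=O)OCc2ccccc2)c(CC2(CCCCCCCCCCCOCc3ccccc3)OCCO2)c1
F2 | step 6 | benzyl 2-acetyl-4-{2-[11-(benzyloxy)undecyl]-1,3-dioxolan-2-yl}but-2-enoate (E/Z mixture) | CC(=O)C(=CCC1(CCCCCCCCCCCOCc2ccccc2)OCCO1)C(=O)OCc1ccccc1
F3 | step 6 | 1-benzyl 5-methyl 3-{[2-(11-(benzyloxy)undecyl)-1,3-dioxolan-2-yl]methyl}-2-[1-(trimethylsilyloxy)ethylidene]pentanedioate | COC(=O)CC(CC1(CCCCCCCCCCCOCc2ccccc2)OCCO1)C(C(=O)OCc1ccccc1)=C(C)O[Si](C)(C)C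
F4 | step 7 | (E)-5-{2-[11-(benzyloxy)undecyl]-1,3-dioxolan-2-yl}pent-3-en-2-one | CC(=O)/C=C/CC1(CCCCCCCCCCCOCc2ccccc2)OCCO1
F5 | step 7 | dibenzyl 2-(1-{2-[11-(benzyloxy)undecyl]-1,3-dioxolan-2-yl}-4-oxopentan-2-yl)propanedioate | CC(=O)CC(CC1(CCCCCCCCCCCOCc2ccccc2)OCCO1)C(C(=O)OCc1ccccc1)C(=O)OCc1ccccc1
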